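The numbers in the tables are calculated with constants of no real substance; noise was put on by code.

The vessel is closed and stirred, at constant volume and temperature. My decision is how much incoming ligand to charge for the complex with two exchanged to become the main form within 40 h.

| flask | starting complex | incoming ligand | leaving ligand | capture agent | remark | time |
|---|---|---|---|---|---|---|
| delta | 13 mM | 9.6 mM | 13 mM | 13 mM | run made earlier |  |
| alpha | 13 mM | 44 mM | 13 mM | 13 mM | run made earlier |  |
| maple | 13 mM | 13.0 mM | 13.0 mM | 13.0 mM |  | 40 h |
| elm | 13 mM | 52.0 mM | 13.0 mM | 13.0 mM |  | 40 h |
| ash | 13 mM | 19.5 mM | 13.0 mM | 13.0 mM |  | 40 h |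

| run | time / h | complex with two exchanged / % | complex with four exchanged / % |
|---|---|---|---|
| delta | 1.50 | 0 | 0 |
| delta | 2.50 | 0.3 | 0.3 |
| delta | 4.00 | 0.5 | 0.1 |
| delta | 6.00 | 0 | 0.6 |
| delta | 8.00 | 0.6 | 0 |
| delta | 12.0 | 1.9 | 0.6 |
| delta | 20.0 | 3.7 | 0 |
| alpha | 1.50 | 0.8 | 0 |
| alpha | 2.50 | 2.4 | 0 |
| alpha | 4.00 | 3.0 | 0 |
| alpha | 6.00 | 7.2 | 0 |
| alpha | 8.00 | 10.4 | 0 |
| alpha | 12.0 | 16.7 | 0.2 |
| alpha | 20.0 | 25.9 | 0 |

(standard deviation of a reading: 0.5 percentage points)

- which of these holds the largest part of the starting complex at the end of maple (complex with three exchanged / starting complex / complex with one exchanged / complex with four exchanged / complex with two exchanged)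
- which of these holds the largest part of the starting complex at the end of elm (complex with three exchanged / starting complex / complex with one exchanged / complex with four exchanged / complex with two exchanged)
- which of these holds the largest part of the starting complex at the end of ash (complex with three exchanged / starting complex / complex with one exchanged / complex with four exchanged / complex with two exchanged)
- amount of complex with two exchanged at the end of maple, in percent of the starting complex charged



I reckon with exposure, meaning the mean [incoming ligand] times the time, and replace the falling ligand curve by that mean. Each complex with two exchanged has taken two ligands, so I put the mean below the charge by the [complex with two exchanged] formed. At 20.0 h, delta reads 3.7% on a mean of 9.12 mM, and alpha reads 25.9% on 40.6 mM. The exposure exponent, the power of exposure that the two-exchanged reading follows, is therefore 1.30, a reading that carries the scatter of 0.5 percentage points. It stands below the 2 of two successive exchanges at their very start, and I use it only to scale the two-exchanged reading, because neither run reads complex with one exchanged.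

Scaling from delta, maple has a mean near 11.1 mM and gives 11.8%. Ash has a mean near 16.3 mM and gives 19.5%. Elm lies beyond alpha's exposure, but even a mean of 39.0 mM gives 60.6%, so I leave ash and charge elm.

The forecast, reading “four sequential exchanges, each first order in free incoming ligand”, names starting complex for maple, complex with two exchanged for elm and complex with one exchanged for ash, with 10% for maple.

The flasks give starting complex in maple at 71.0%, complex with two exchanged in elm at 37.3%, and starting complex in ash at 60.0%, with 9.75% of complex with two exchanged in maple.

    starting complex + incoming ligand ⇌ leaving ligand + complex with one exchanged (K = 6.62, k = 0.901 L mol⁻¹ h⁻¹)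
    complex with three exchanged + incoming ligand ⇌ leaving ligand + complex with four exchanged (K = 1.34, k = 0.199 L mol⁻¹ h⁻¹)
    complex with one exchanged + incoming ligand ⇌ leaving ligand + complex with two exchanged (K = 19.4, k = 4.56 L mol⁻¹ h⁻¹)
    complex with two exchanged + capture agent → trapped intermediate (k = 2.15 L mol⁻¹ h⁻¹)
    complex with two exchanged + incoming ligand ⇌ leaving ligand + complex with three exchanged (K = 0.134, k = 1.79 L mol⁻¹ h⁻¹)

Maple's actual mean ligand, weighted from its start, middle and end, is 9.81 mM, lower than my 11.1 mM, and the exponent then gives 10.0%. On ash, the same steps give 16.8% against 16.1%. Maple has not come to rest at 40 h. By 400 h, its complex with two exchanged falls to 1.23%, its trapped intermediate rises from 5.50% to 42.6%, and its starting complex falls to 48.5%. Its incoming ligand stands at 4.58% of the charge.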